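**Plan**

- Numbering: C1 (CH bearing the guaiacyl ring), C2 (bears C9', the CH2OSO3H carbon), C3 (bears C9, the CH2OH carbon), C4 (CH2), C4a/C8a (fusion to ring A). The guaiacyl ring on C1 and the C2–C3 bond sit on the two carbons of what can be one ester-substituted alkyne (C1≡C2–C9'), so retrosynthesis cuts C1–aryl and C2–C3 together.
- Further cuts: C8a–C1 (Sonogashira coupling) and the C4 side chain, back to O-benzylvanillin, propargyl alcohol, methyl propiolate and a commercial arylboronic acid.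
- Forward: ring A is elaborated (iodination, benzylic chain extension, Z-semihydrogenation, propiolate coupling, phosphorylation). One nickel-catalysed arylative cyclisation then attaches the pendant ring and closes ring B, leaving a vinyl group as masked C9.
- Stereochemistry: C3 from the chiral P,N ligand on nickel; C1 by cis reduction of C1=C2 from the C3–H face of the derived unsaturated lactone; C2 by base epimerisation of the C9' aldehyde to the all-trans arrangement.
- The lactone keeps C9 and C9' at different oxidation levels, so O9 is masked (BOM), only O9' is sulfated, and one hydrogenolysis finishes.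

Key step: step 8

Remark: the target is drawn as the free hydrogen sulfate; it is released from its sodium salt in the last step and would be stored as the salt.
Remark: the ligand enantiomer that gives the (3S) key-step product is chosen by trial.
Abbreviations: Bn = benzyl, BOM = benzyloxymethyl, t-Bu-PHOX = 4-tert-butyl-2-[2-(diphenylphosphino)phenyl]-4,5-dihydrooxazole.

**Route**

Step 1
Reactants: 1 4-(benzyloxy)-3-methoxybenzaldehyde
Product: 2 4-(benzyloxy)-2-iodo-5-methoxybenzaldehyde
Conditions: I2, CF3CO2Ag, CH2Cl2, rt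
Reagents that add atoms: iodine, II
Why: Electrophilic aromatic iodination, in which the formyl group drains the para benzyloxy oxygen so that the methoxy group directs iodine to its own para position (ortho to CHO), the carbon that becomes C8a.

Step 2
Reactants: 2 4-(benzyloxy)-2-iodo-5-methoxybenzaldehyde
Product: 3 [4-(benzyloxy)-2-iodo-5-methoxyphenyl]methanol
Conditions: NaBH4, MeOH/THF, 0 °C
Reagents that add atoms: none
Why: Borohydride reduction of an aryl aldehyde, to which the aryl iodide and the benzyl ether are inert.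

Step 3
Reactants: 3 [4-(benzyloxy)-2-iodo-5-methoxyphenyl]methanol
Product: 4 1-(benzyloxy)-4-(bromomethyl)-5-iodo-2-methoxybenzene
Conditions: PBr3, CH2Cl2, 0 °C
Reagents that add atoms: phosphorus tribromide, BrP(Br)Br
Why: Bromination of an electron-rich benzylic alcohol through its phosphite ester, the reactive bromide being used without storage.

Step 4
Reactants: 4 1-(benzyloxy)-4-(bromomethyl)-5-iodo-2-methoxybenzene; 5 prop-2-yn-1-ol
Product: 6 4-[4-(benzyloxy)-2-iodo-5-methoxyphenyl]but-2-yn-1-ol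
Conditions: CuI, Cs2CO3, MeCN, rt
Reagents that add atoms: none
Why: Copper-mediated sp–sp3 coupling in which the alkynylcopper species from 5 is C-benzylated by the activated bromide, while the aryl iodide does not react with copper alone at room temperature.

Step 5
Reactants: 6 4-[4-(benzyloxy)-2-iodo-5-methoxyphenyl]but-2-yn-1-ol
Product: 7 (2Z)-4-[4-(benzyloxy)-2-iodo-5-methoxyphenyl]but-2-en-1-ol
Conditions: H2 (1 atm), Pd/CaCO3 poisoned with Pb(OAc)2, quinoline, EtOAc, rt
Reagents that add atoms: none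
Why: Lindlar semihydrogenation, in which syn delivery of hydrogen on the poisoned surface sets the Z alkene and the deactivated catalyst should leave the aryl iodide and benzyl ether intact.

Step 6
Reactants: 7 (2Z)-4-[4-(benzyloxy)-2-iodo-5-methoxyphenyl]but-2-en-1-ol; 8 methyl prop-2-ynoate
Product: 9 methyl 3-{5-(benzyloxy)-2-[(2Z)-4-hydroxybut-2-en-1-yl]-4-methoxyphenyl}prop-2-ynoate
Conditions: PdCl2(PPh3)2 (5 mol%), CuI (10 mol%), K2CO3, THF, 60 °C, slow addition of 8
Reagents that add atoms: none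
Why: Sonogashira coupling of the aryl iodide, run with a carbonate base instead of an amine to avoid conjugate addition to the propiolate, and placed before phosphorylation because a free allylic alcohol, unlike an allylic phosphate, is not ionised by the palladium catalyst.

Step 7
Reactants: 9 methyl 3-{5-(benzyloxy)-2-[(2Z)-4-hydroxybut-2-en-1-yl]-4-methoxyphenyl}prop-2-ynoate
Product: 10 methyl 3-{5-(benzyloxy)-2-[(2Z)-4-[(diethoxyphosphoryl)oxy]but-2-en-1-yl]-4-methoxyphenyl}prop-2-ynoate
Conditions: ClP(O)(OEt)2, pyridine, DMAP (cat.), CH2Cl2, 0 °C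
Reagents that add atoms: diethyl chlorophosphate, CCOP(=O)(Cl)OCC
Why: O-Phosphorylation of a primary allylic alcohol under mild amine base, conditions under which the β-aryl ynoate is not attacked.

Step 8
Reactants: 10 methyl 3-{5-(benzyloxy)-2-[(2Z)-4-[(diethoxyphosphoryl)oxy]but-2-en-1-yl]-4-methoxyphenyl}prop-2-ynoate; 11 [4-(benzyloxy)-3-methoxyphenyl]boronic acid
Product: 12 methyl (3S)-7-(benzyloxy)-1-[4-(benzyloxy)-3-methoxyphenyl]-3-ethenyl-6-methoxy-3,4-dihydronaphthalene-2-carboxylate
Conditions: 11 (2 equiv), Ni(OAc)2·4H2O (10 mol%), t-Bu-PHOX (10 mol%, the enantiomer that delivers (3S)-12), MeCN/2-MeTHF, 80 °C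
Reagents that add atoms: none
Why: Transmetallation of 11 to the divalent nickel acetate complex gives an arylnickel species that adds syn across the ynoate (aryl to C1, nickel to the ester-bearing C2); the resulting alkenylnickel, with nickel trans to ring A, equilibrates through its nickel allenolate with the isomer having nickel cis to ring A, which alone can insert the tethered Z-alkene, and β-elimination of diethyl phosphate then releases the vinyl group and divalent nickel, an overall SN2' displacement that forms C2–C3. The closest known reaction type is the nickel-catalysed anti-carbometallative cyclisation of alkyne-tethered Z-allylic phosphates with arylboronic acids under chiral phosphinooxazoline ligands; an ynoate carried on an arene tether extends that substrate class. Ring B closes in the 6-exo-trig mode, C2 attacking the proximal alkene carbon, which becomes C3. The C3 stereocentre is set by the chiral P,N ligand, which selects the alkene face in the insertion, and the Z geometry of the allylic phosphate is kept because this reaction type is most selective with Z substrates. The step needs aryl delivery to C1 and not C2, secured by the ester polarising the alkyne and stabilising nickel at C2, and it needs cyclisation to outrun protodenickelation, helped by the ester-assisted E/Z isomerisation and the six-membered ring being formed.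

Step 9
Reactants: 12 methyl (3S)-7-(benzyloxy)-1-[4-(benzyloxy)-3-methoxyphenyl]-3-ethenyl-6-methoxy-3,4-dihydronaphthalene-2-carboxylate
Product: 15 (3aR)-7-(benzyloxy)-9-[4-(benzyloxy)-3-methoxyphenyl]-6-methoxy-3a,4-dihydronaphtho[2,3-c]furan-1(3H)-one, via aldehyde 13 (not isolated), via hydroxy ester 14 (not isolated)
Conditions: O3, CH2Cl2/MeOH, −78 °C (Sudan Red 7B end point); NaBH4, −78 → 0 °C; then p-TsOH·H2O (cat.), CH2Cl2, rt
Reagents that add atoms: ozone, [O-][O+]=O
Why: Ozonolysis with reductive work-up cleaves the monosubstituted vinyl group, which should react far faster than the hindered, ester-deactivated C1=C2 alkene or the arenes, the in situ borohydride reduction prevents the epimerisable C3 aldehyde from accumulating, and the C9 alcohol then lactonises onto the neighbouring ester (5-exo-trig acyl substitution).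

Step 10
Reactants: 15 (3aR)-7-(benzyloxy)-9-[4-(benzyloxy)-3-methoxyphenyl]-6-methoxy-3a,4-dihydronaphtho[2,3-c]furan-1(3H)-one
Product: 16 (3aR,9S,9aS)-7-(benzyloxy)-9-[4-(benzyloxy)-3-methoxyphenyl]-6-methoxy-3a,4,9,9a-tetrahydronaphtho[2,3-c]furan-1(3H)-one
Conditions: NiCl2·6H2O (30 mol%), NaBH4, MeOH/THF, 0 °C
Reagents that add atoms: none
Why: Conjugate reduction of the α,β-unsaturated lactone on Ni2B formed in situ, which should deliver hydrogen to C1 and C2 from the convex face carrying the C3–H (C4 and C9 tilt to the other face), fixing C1 with the aryl group cis to the C9 substituent and giving the cis-fused lactone without cleaving the benzyl ethers.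

Step 11
Reactants: 16 (3aR,9S,9aS)-7-(benzyloxy)-9-[4-(benzyloxy)-3-methoxyphenyl]-6-methoxy-3a,4,9,9a-tetrahydronaphtho[2,3-c]furan-1(3H)-one
Product: 17 (1S,2S,3R)-7-(benzyloxy)-1-[4-(benzyloxy)-3-methoxyphenyl]-3-(hydroxymethyl)-N,6-dimethoxy-N-methyl-1,2,3,4-tetrahydronaphthalene-2-carboxamide
Conditions: MeNH(OMe)·HCl, AlMe3, CH2Cl2, 0 °C → rt
Reagents that add atoms: N,O-dimethylhydroxylamine hydrochloride, CNOC.Cl
Why: Weinreb aminolysis of the γ-lactone by the aluminium amide made from AlMe3, which frees only O9 and leaves C9' as an amide, so the two CH2O termini become chemically different.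

Step 12
Reactants: 17 (1S,2S,3R)-7-(benzyloxy)-1-[4-(benzyloxy)-3-methoxyphenyl]-3-(hydroxymethyl)-N,6-dimethoxy-N-methyl-1,2,3,4-tetrahydronaphthalene-2-carboxamide
Product: 18 (1S,2S,3R)-7-(benzyloxy)-1-[4-(benzyloxy)-3-methoxyphenyl]-3-{[(benzyloxy)methoxy]methyl}-N,6-dimethoxy-N-methyl-1,2,3,4-tetrahydronaphthalene-2-carboxamide
Conditions: BOMCl, i-Pr2NEt, Bu4NI (cat.), CH2Cl2, rt
Reagents that add atoms: benzyl chloromethyl ether, ClCOCc1ccccc1
Why: Alkylation of the primary alcohol to its BOM acetal under amine base, which avoids the alkoxide that would re-close the lactone and installs a group removable in the final hydrogenolysis.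

Step 13
Reactants: 18 (1S,2S,3R)-7-(benzyloxy)-1-[4-(benzyloxy)-3-methoxyphenyl]-3-{[(benzyloxy)methoxy]methyl}-N,6-dimethoxy-N-methyl-1,2,3,4-tetrahydronaphthalene-2-carboxamide
Product: 20 (1S,2R,3R)-7-(benzyloxy)-1-[4-(benzyloxy)-3-methoxyphenyl]-3-{[(benzyloxy)methoxy]methyl}-6-methoxy-1,2,3,4-tetrahydronaphthalene-2-carbaldehyde, via cis aldehyde 19 (not isolated)
Conditions: LiAlH4, THF, −78 → 0 °C, aqueous work-up; then DBU, CH2Cl2, rt
Reagents that add atoms: none
Why: Weinreb amide reduction stops at the aldehyde through the chelated tetrahedral intermediate, and DBU-mediated enolisation then epimerises only C2 (C1 and C3 are not enolisable) to the thermodynamically preferred 1,2-trans-2,3-trans isomer with all three substituents pseudo-equatorial.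

Step 14
Reactants: 20 (1S,2R,3R)-7-(benzyloxy)-1-[4-(benzyloxy)-3-methoxyphenyl]-3-{[(benzyloxy)methoxy]methyl}-6-methoxy-1,2,3,4-tetrahydronaphthalene-2-carbaldehyde
Product: 21 [(1S,2R,3R)-7-(benzyloxy)-1-[4-(benzyloxy)-3-methoxyphenyl]-3-{[(benzyloxy)methoxy]methyl}-6-methoxy-1,2,3,4-tetrahydronaphthalen-2-yl]methanol
Conditions: NaBH4, MeOH/THF, 0 °C
Reagents that add atoms: none
Why: Borohydride reduction of the aldehyde gives the C9' alcohol and locks the C2 configuration, since the centre is no longer enolisable.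

Step 15
Reactants: 21 [(1S,2R,3R)-7-(benzyloxy)-1-[4-(benzyloxy)-3-methoxyphenyl]-3-{[(benzyloxy)methoxy]methyl}-6-methoxy-1,2,3,4-tetrahydronaphthalen-2-yl]methanol
Product: 23 sodium [(1S,2R,3R)-7-(benzyloxy)-1-[4-(benzyloxy)-3-methoxyphenyl]-3-{[(benzyloxy)methoxy]methyl}-6-methoxy-1,2,3,4-tetrahydronaphthalen-2-yl]methyl sulfate, via pyridinium sulfate 22 (not isolated)
Conditions: SO3·pyridine, pyridine, rt; then aq. NaHCO3
Reagents that add atoms: sulfur trioxide–pyridine complex, [O-]S(=O)(=O)[n+]1ccccc1; sodium hydrogen carbonate, [Na+].OC([O-])=O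
Why: O-Sulfation of the only free hydroxyl group (both phenols and O9 are masked) with the amine–SO3 complex, followed by cation exchange to the stable sodium salt.

Step 16
Reactants: 23 sodium [(1S,2R,3R)-7-(benzyloxy)-1-[4-(benzyloxy)-3-methoxyphenyl]-3-{[(benzyloxy)methoxy]methyl}-6-methoxy-1,2,3,4-tetrahydronaphthalen-2-yl]methyl sulfate
Product: 25 [(1S,2R,3R)-7-hydroxy-1-(4-hydroxy-3-methoxyphenyl)-3-(hydroxymethyl)-6-methoxy-1,2,3,4-tetrahydronaphthalen-2-yl]methyl hydrogen sulfate, via sodium salt 24 (not isolated)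
Conditions: H2 (1 atm), 10% Pd/C, MeOH, rt; filter; then aq. HCl (1.0 equiv), 0 °C, reversed-phase (C18) desalting
Reagents that add atoms: none
Why: Catalytic hydrogenolysis removes both aryl benzyl ethers and the BOM group (its hemiacetal loses formaldehyde) under neutral conditions that sulfate monoester salts tolerate, and cold protonation then gives the hydrogen sulfate.

**Compound list**

1 | 4-(benzyloxy)-3-methoxybenzaldehyde (O-benzylvanillin) | COc1cc(C=O)ccc1OCc1ccccc1 | starting material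
2 | 4-(benzyloxy)-2-iodo-5-methoxybenzaldehyde | COc1cc(C=O)c(I)cc1OCc1ccccc1 | intermediate
3 | [4-(benzyloxy)-2-iodo-5-methoxyphenyl]methanol | COc1cc(CO)c(I)cc1OCc1ccccc1 | intermediate
4 | 1-(benzyloxy)-4-(bromomethyl)-5-iodo-2-methoxybenzene | COc1cc(CBr)c(I)cc1OCc1ccccc1 | intermediate
5 | prop-2-yn-1-ol (propargyl alcohol) | C#CCO | starting material
6 | 4-[4-(benzyloxy)-2-iodo-5-methoxyphenyl]but-2-yn-1-ol | COc1cc(CC#CCO)c(I)cc1OCc1ccccc1 | intermediate
7 | (2Z)-4-[4-(benzyloxy)-2-iodo-5-methoxyphenyl]but-2-en-1-ol | COc1cc(C/C=C\CO)c(I)cc1OCc1ccccc1 | intermediate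
8 | methyl prop-2-ynoate (methyl propiolate) | C#CC(=O)OC | starting material
9 | methyl 3-{5-(benzyloxy)-2-[(2Z)-4-hydroxybut-2-en-1-yl]-4-methoxyphenyl}prop-2-ynoate | COC(=O)C#Cc1cc(OCc2ccccc2)c(OC)cc1C/C=C\CO | intermediate
10 | methyl 3-{5-(benzyloxy)-2-[(2Z)-4-[(diethoxyphosphoryl)oxy]but-2-en-1-yl]-4-methoxyphenyl}prop-2-ynoate | COC(=O)C#Cc1cc(OCc2ccccc2)c(OC)cc1C/C=C\COP(=O)(OCC)OCC | intermediate
11 | [4-(benzyloxy)-3-methoxyphenyl]boronic acid | COc1cc(B(O)O)ccc1OCc1ccccc1 | starting material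
12 | methyl (3S)-7-(benzyloxy)-1-[4-(benzyloxy)-3-methoxyphenyl]-3-ethenyl-6-methoxy-3,4-dihydronaphthalene-2-carboxylate | COC(=O)C1=C(c2ccc(OCc3ccccc3)c(OC)c2)c2cc(OCc3ccccc3)c(OC)cc2C[C@H]1C=C | intermediate
13 | methyl (3R)-7-(benzyloxy)-1-[4-(benzyloxy)-3-methoxyphenyl]-3-formyl-6-methoxy-3,4-dihydronaphthalene-2-carboxylate | COC(=O)C1=C(c2ccc(OCc3ccccc3)c(OC)c2)c2cc(OCc3ccccc3)c(OC)cc2C[C@H]1C=O | intermediate
14 | methyl (3R)-7-(benzyloxy)-1-[4-(benzyloxy)-3-methoxyphenyl]-3-(hydroxymethyl)-6-methoxy-3,4-dihydronaphthalene-2-carboxylate | COC(=O)C1=C(c2ccc(OCc3ccccc3)c(OC)c2)c2cc(OCc3ccccc3)c(OC)cc2C[C@H]1CO | intermediate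
15 | (3aR)-7-(benzyloxy)-9-[4-(benzyloxy)-3-methoxyphenyl]-6-methoxy-3a,4-dihydronaphtho[2,3-c]furan-1(3H)-one (C9'–O9 lactone, C1=C2 retained) | O=C1OC[C@@H]2Cc3cc(OC)c(OCc4ccccc4)cc3C(c3ccc(OCc4ccccc4)c(OC)c3)=C12 | intermediate
16 | (3aR,9S,9aS)-7-(benzyloxy)-9-[4-(benzyloxy)-3-methoxyphenyl]-6-methoxy-3a,4,9,9a-tetrahydronaphtho[2,3-c]furan-1(3H)-one (all-cis lactone) | COc1cc([C@H]2c3cc(OCc4ccccc4)c(OC)cc3C[C@H]3COC(=O)[C@@H]23)ccc1OCc1ccccc1 | intermediate
17 | (1S,2S,3R)-7-(benzyloxy)-1-[4-(benzyloxy)-3-methoxyphenyl]-3-(hydroxymethyl)-N,6-dimethoxy-N-methyl-1,2,3,4-tetrahydronaphthalene-2-carboxamide | COc1cc([C@H]2c3cc(OCc4ccccc4)c(OC)cc3C[C@@H](CO)[C@H]2C(=O)N(C)OC)ccc1OCc1ccccc1 | intermediate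
18 | (1S,2S,3R)-7-(benzyloxy)-1-[4-(benzyloxy)-3-methoxyphenyl]-3-{[(benzyloxy)methoxy]methyl}-N,6-dimethoxy-N-methyl-1,2,3,4-tetrahydronaphthalene-2-carboxamide | COc1cc([C@H]2c3cc(OCc4ccccc4)c(OC)cc3C[C@@H](COCOCc3ccccc3)[C@H]2C(=O)N(C)OC)ccc1OCc1ccccc1 | intermediate
19 | (1S,2S,3R)-7-(benzyloxy)-1-[4-(benzyloxy)-3-methoxyphenyl]-3-{[(benzyloxy)methoxy]methyl}-6-methoxy-1,2,3,4-tetrahydronaphthalene-2-carbaldehyde (all-cis) | COc1cc([C@H]2c3cc(OCc4ccccc4)c(OC)cc3C[C@@H](COCOCc3ccccc3)[C@H]2C=O)ccc1OCc1ccccc1 | intermediate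
20 | (1S,2R,3R)-7-(benzyloxy)-1-[4-(benzyloxy)-3-methoxyphenyl]-3-{[(benzyloxy)methoxy]methyl}-6-methoxy-1,2,3,4-tetrahydronaphthalene-2-carbaldehyde (1,2-trans-2,3-trans) | COc1cc([C@H]2c3cc(OCc4ccccc4)c(OC)cc3C[C@@H](COCOCc3ccccc3)[C@@H]2C=O)ccc1OCc1ccccc1 | intermediate
21 | [(1S,2R,3R)-7-(benzyloxy)-1-[4-(benzyloxy)-3-methoxyphenyl]-3-{[(benzyloxy)methoxy]methyl}-6-methoxy-1,2,3,4-tetrahydronaphthalen-2-yl]methanol | COc1cc([C@H]2c3cc(OCc4ccccc4)c(OC)cc3C[C@@H](COCOCc3ccccc3)[C@@H]2CO)ccc1OCc1ccccc1 | intermediate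
22 | pyridinium salt of the C9' sulfate monoester of 21 | COc1cc([C@H]2c3cc(OCc4ccccc4)c(OC)cc3C[C@@H](COCOCc3ccccc3)[C@@H]2COS(=O)(=O)[O-])ccc1OCc1ccccc1.c1cc[nH+]cc1 | intermediate
23 | sodium [(1S,2R,3R)-7-(benzyloxy)-1-[4-(benzyloxy)-3-methoxyphenyl]-3-{[(benzyloxy)methoxy]methyl}-6-methoxy-1,2,3,4-tetrahydronaphthalen-2-yl]methyl sulfate | COc1cc([C@H]2c3cc(OCc4ccccc4)c(OC)cc3C[C@@H](COCOCc3ccccc3)[C@@H]2COS(=O)(=O)[O-])ccc1OCc1ccccc1.[Na+] | intermediate
24 | sodium [(1S,2R,3R)-7-hydroxy-1-(4-hydroxy-3-methoxyphenyl)-3-(hydroxymethyl)-6-methoxy-1,2,3,4-tetrahydronaphthalen-2-yl]methyl sulfate | COc1cc([C@H]2c3cc(O)c(OC)cc3C[C@@H](CO)[C@@H]2COS(=O)(=O)[O-])ccc1O.[Na+] | intermediate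
25 | [(1S,2R,3R)-7-hydroxy-1-(4-hydroxy-3-methoxyphenyl)-3-(hydroxymethyl)-6-methoxy-1,2,3,4-tetrahydronaphthalen-2-yl]methyl hydrogen sulfate (CNP0184747.1) | COc1cc([C@H]2c3cc(O)c(OC)cc3C[C@@H](CO)[C@@H]2COS(=O)(=O)O)ccc1O | target

**Step count and risks**

Total: 16 steps. Longest linear sequence: 16 steps from 1; compounds 5, 8 and 11 are commercial and enter directly.

Steps most likely to fail:

Step 8. The alkenylnickel may be protonated before it isomerises and cyclises, the aryl group may be delivered to the wrong alkyne carbon, or the alkene faces may be poorly discriminated. The fallback closes ring B first and adds the aryl group afterwards, setting out from 9 and returning at 12. Conjugate addition of pyrrolidine to the ynoate of 9 and hydrolysis of the enamine with aqueous AcOH would give the β-keto ester methyl 3-{5-(benzyloxy)-2-[(2Z)-4-hydroxybut-2-en-1-yl]-4-methoxyphenyl}-3-oxopropanoate F1. ClCO2Me and pyridine would convert its alcohol into the allylic methyl carbonate F2. An intramolecular Tsuji–Trost asymmetric allylic alkylation (Pd2(dba)3, the chiral 1,2-diaminocyclohexane bis(2-diphenylphosphinobenzamide) ligand, CH2Cl2) would close ring B through the keto ester carbon and set C3, giving the vinyl tetralone ester methyl (3S)-7-(benzyloxy)-3-ethenyl-6-methoxy-1-oxo-1,2,3,4-tetrahydronaphthalene-2-carboxylate F3. NaH and PhNTf2 would give the enol triflate F4, and Suzuki–Miyaura coupling of it with 11 (Pd(PPh3)4, K3PO4, dioxane/H2O) would form the C1–aryl bond and return to 12.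

Step 10. Reduction of the tetrasubstituted, doubly aryl-substituted alkene on Ni2B may stall, or hydrogen may be delivered without full facial control. The fallback is true surface hydrogenation, for which cis delivery to the convex face of fused unsaturated lactones is best established, setting out from 15 and returning at 16. Hydrogenation of 15 over Pd/C (H2 under pressure, EtOAc/AcOH) would be run to completion, accepting loss of both benzyl ethers, to give the all-cis bis-phenol lactone F5. Re-benzylation of both phenols (BnBr, K2CO3, DMF) would return to 16.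

Step 6. The free allylic alcohol or the base may add to methyl propiolate, the propiolate may oligomerise, and coupling at the hindered, electron-rich iodide may be slow. The fallback builds the ynoate by carboxylation of an arylacetylide and not by coupling a propiolate, setting out from 7 and returning at 9. TBSCl and imidazole would give the silyl ether F6. Sonogashira coupling with ethynyltrimethylsilane (PdCl2(PPh3)2, CuI, Et3N) would give the silylalkyne F7, and K2CO3 in MeOH would free the terminal alkyne F8. Deprotonation with n-BuLi at −78 °C and trapping with ClCO2Me would give the ynoate silyl ether F9, and HF·pyridine would remove the silyl group and return to 9.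

**Further compounds**

F1 | step 8 | methyl 3-{5-(benzyloxy)-2-[(2Z)-4-hydroxybut-2-en-1-yl]-4-methoxyphenyl}-3-oxopropanoate | COC(=O)CC(=O)c1cc(OCc2ccccc2)c(OC)cc1C/C=C\CO
F2 | step 8 | methyl 3-{5-(benzyloxy)-4-methoxy-2-[(2Z)-4-[(methoxycarbonyl)oxy]but-2-en-1-yl]phenyl}-3-oxopropanoate | COC(=O)CC(=O)c1cc(OCc2ccccc2)c(OC)cc1C/C=C\COC(=O)OC
F3 | step 8 | methyl (3S)-7-(benzyloxy)-3-ethenyl-6-methoxy-1-oxo-1,2,3,4-tetrahydronaphthalene-2-carboxylate (C2 enolisable, undefined) | COC(=O)C1C(=O)c2cc(OCc3ccccc3)c(OC)cc2C[C@H]1C=C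
F4 | step 8 | methyl (3S)-7-(benzyloxy)-3-ethenyl-6-methoxy-1-{[(trifluoromethyl)sulfonyl]oxy}-3,4-dihydronaphthalene-2-carboxylate | COC(=O)C1=C(OS(=O)(=O)C(F)(F)F)c2cc(OCc3ccccc3)c(OC)cc2C[C@H]1C=C
F5 | step 10 | (3aR,9S,9aS)-7-hydroxy-9-(4-hydroxy-3-methoxyphenyl)-6-methoxy-3a,4,9,9a-tetrahydronaphtho[2,3-c]furan-1(3H)-one | COc1cc([C@H]2c3cc(O)c(OC)cc3C[C@H]3COC(=O)[C@@H]23)ccc1O
F6 | step 6 | {[(2Z)-4-[4-(benzyloxy)-2-iodo-5-methoxyphenyl]but-2-en-1-yl]oxy}(tert-butyl)dimethylsilane | COc1cc(C/C=C\CO[Si](C)(C)C(C)(C)C)c(I)cc1OCc1ccccc1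
F7 | step 6 | {[(2Z)-4-{4-(benzyloxy)-5-methoxy-2-[(trimethylsilyl)ethynyl]phenyl}but-2-en-1-yl]oxy}(tert-butyl)dimethylsilane | C[Si](C)(C)C#Cc1cc(OCc2ccccc2)c(OC)cc1C/C=C\CO[Si](C)(C)C(C)(C)C
F8 | step 6 | {[(2Z)-4-[4-(benzyloxy)-2-ethynyl-5-methoxyphenyl]but-2-en-1-yl]oxy}(tert-butyl)dimethylsilane | C#Cc1cc(OCc2ccccc2)c(OC)cc1C/C=C\CO[Si](C)(C)C(C)(C)C
F9 | step 6 | methyl 3-{5-(benzyloxy)-2-[(2Z)-4-{[tert-butyl(dimethyl)silyl]oxy}but-2-en-1-yl]-4-methoxyphenyl}prop-2-ynoate | COC(=O)C#Cc1cc(OCc2ccccc2)c(OC)cc1C/C=C\CO[Si](C)(C)C(C)(C)C
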